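The earlier runs and the new flask are simulated with made-up constants, and the scatter is random.

Hold the last amber reading against the first amber slope before believing any fitted curve.

| flask | starting material | coupling partner | free catalyst | time |
|---|---|---|---|---|
| amber | 1.00 M | 2.50 M | 0.0500 M |  |
| grey | 0.500 M | 2.00 M | 0.0500 M |  |
| green | 2.00 M | 2.50 M | 0.0500 M |  |
| blue | 1.00 M | 2.50 M | 0.0250 M |  |
| teal | 0.330 M | 2.50 M | 0.0170 M | 26 min |

- amber run (time / min: [target] / M): 1.5: 0.018; 4.5: 0.059; 8.6: 0.134; 14: 0.203; 19: 0.253; 26: 0.282
- grey run (time / min: [target] / M): 1.5: 0.027; 4.5: 0.013; 8.6: 0.044; 14: 0.046; 19: 0.081; 26: 0.095
- green run (time / min: [target] / M): 1.5: 0.052; 4.5: 0.157; 8.6: 0.415; 14: 0.685; 19: 0.821; 26: 0.911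
- blue run (time / min: [target] / M): 1.5: 0.019; 4.5: 0.057; 8.6: 0.097; 14: 0.149; 19: 0.204; 26: 0.259

(standard deviation of a reading: 0.01 M)

- Overall: starting material + coupling partner -> target, with free catalyst as catalyst.
- Constant volume, constant temperature.
- "The second partner" is coupling partner.
- An order is taken over about fifteen percent of the charge, up and down.

- the exponent of [coupling partner] in the starting rate at the charge of the amber run (at the point where two percent of the starting material have become target)
- the exponent of [starting material] in the starting rate at the charge of the amber run (at the point where two percent of the starting material have become target) (one fixed amount of target, the same in the runs compared)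
- target in the teal run at 26 min, as a share of the starting material charged

I turned the question round: what would have to be true for the teal flask to keep what it makes? Amber began at 0.0131 M min⁻¹, yet between its last two readings it rose at 0.00414 M min⁻¹, less than that, with target at 28.2% of the charge. I read this as target being lost while it was still being made, and I took that loss as pseudo-first-order in target at a fixed partner charge. So I named a working lifetime of target, the last amber level over the first amber slope:

lifetime = 21.5 min

Keeping would need a lifetime well beyond the 26 min asked. Teal has the partner charge of amber, so I carried the lifetime over, and it stood below that time.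

The blue and amber readings at 8.6 min gave me a catalyst order, from that one pair of readings:

order = 0.466

I counted the share made per minute as independent of the starting charge, which is first order in starting material, where the forecast read 1.4:

teal pace = 0.00793 min⁻¹

share kept = 58.0%

teal share = 20.6% × kept = 12.0%

The forecast gave a partner order of 1, a starting-material order of 1.4 and a teal share of 17%, the last taken from its starting rate, “less with depletion and stalling”.

The simulation gave a partner order of 1.0, a starting-material order of 1.1 and a teal share of 10.3%.

    2 free catalyst ⇌ catalyst dimer, settled at all times (102.0 L mol⁻¹)
    free catalyst + starting material + coupling partner → target + free catalyst (0.3822 L² mol⁻² min⁻¹)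
    starting material + coupling partner + target → 2 target (0.05898 L² mol⁻² min⁻¹)
    target + coupling partner → side product (0.02922 L mol⁻¹ min⁻¹)

Target goes on with coupling partner to side product. The teal flask run without that step gave 27.4%, against 10.3% with it, a difference of 17 percentage points through that step. My lifetime of 21.5 min gave a kept share of 58.0%, and the ratio of those two teal flasks is 37.6%.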